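Everything rests on opening benzene ring A of unit 1 (benzofuran numbering, unit 2 primed) at C3a–C7a and C4–C5. Ring A bears hydrogen only at C5 and C7, an oxygen at C6 and O1 at C7a; a pyridazine oxygenated at its 3- and 5-positions maps onto C7a, C7, C6 and C5, and an alkyne supplies C3a and C4 in place of the two nitrogens. One thermal step, intramolecular diazine–alkyne cycloaddition followed by loss of N2, thus closes ring A and the dihydrofuran of unit 1 at once, with the (E)-styryl group already on C4. The precursor is the 5-benzyloxypyridazin-3-yl ether of an anti homopropargylic alcohol carrying unit 2, the C3 aryl group and the enyne.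

Key step: step 18

Remarks on the chemistry:
- Protection: phenols are carried as benzyl ethers from step 8 on (methyl ethers serve only while unit 2 is built). A closing Lewis-acid demethylation near room temperature would expose the 3-aryl-4-styryl-dihydrobenzofuran of unit 1 to acid-induced ring closure onto the alkene, whereas benzyl ethers are cleaved at −78 °C.
- Catalyst: in step 6 whichever enantiomer of Rh2(PTAD)4 gives the 3S product is taken.
- Assumption: the allenylindium addition of step 13 is taken to run with net inversion at the propargylic carbon (anti attack of zerovalent palladium on the mesylate, retentive transmetalation, addition on the indium-bearing face).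
- Abbreviation: U2 = (2S,3S)-4-(benzyloxy)-2-[2,4-bis(benzyloxy)phenyl]-3-[3,5-bis(benzyloxy)phenyl]-2,3-dihydrobenzofuran-7-yl.

Step 1
Reactants: 1 2-bromo-5-methoxyphenol
Product: 2 3-bromo-2-hydroxy-6-methoxybenzaldehyde
Conditions: MgCl2, Et3N, (CH2O)n, THF, reflux
Reagents that add atoms: paraformaldehyde (as formaldehyde), C=O
Why: Magnesium-mediated ortho-formylation of phenols (Casnati–Skattebøl reaction) delivers the formyl group only ortho to the phenoxide, and the single free ortho position lies between OH and OMe.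

Step 2
Reactants: 2 3-bromo-2-hydroxy-6-methoxybenzaldehyde; 3 2,4-dimethoxybenzyl alcohol
Product: 4 3-bromo-2-[(2,4-dimethoxybenzyl)oxy]-6-methoxybenzaldehyde
Conditions: PPh3, DIAD, THF, 0 °C to rt
Reagents that add atoms: none
Why: Mitsunobu etherification of an acidic salicylaldehyde-type phenol with a primary benzylic alcohol should be clean, and the benzylic CH2 installed here later becomes C2' of unit 2.

Step 3
Reactants: 4 3-bromo-2-[(2,4-dimethoxybenzyl)oxy]-6-methoxybenzaldehyde; 5 3,5-dimethoxyphenylmagnesium chloride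
Product: 6 rac-{3-bromo-2-[(2,4-dimethoxybenzyl)oxy]-6-methoxyphenyl}(3,5-dimethoxyphenyl)methanol
Conditions: THF, 0 °C to rt; aq NH4Cl
Reagents that add atoms: none
Why: Grignard 1,2-addition to the aldehyde should proceed without touching the aryl bromide at this temperature, and the racemic carbinol centre is erased in step 4.

Step 4
Reactants: 6 rac-{3-bromo-2-[(2,4-dimethoxybenzyl)oxy]-6-methoxyphenyl}(3,5-dimethoxyphenyl)methanol
Product: 7 {3-bromo-2-[(2,4-dimethoxybenzyl)oxy]-6-methoxyphenyl}(3,5-dimethoxyphenyl)methanone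
Conditions: Dess–Martin periodinane, CH2Cl2, rt
Reagents that add atoms: none
Why: Dess–Martin oxidation converts a secondary diaryl carbinol into the ketone under mild conditions that spare the acid-labile dimethoxybenzyl ether.

Step 5
Reactants: 7 {3-bromo-2-[(2,4-dimethoxybenzyl)oxy]-6-methoxyphenyl}(3,5-dimethoxyphenyl)methanone
Product: 8 hydrazone of ketone 7 (E/Z mixture)
Conditions: N2H4·H2O (excess), AcOH (cat.), n-BuOH, 110 °C
Reagents that add atoms: hydrazine hydrate, NN
Why: Acid-catalysed hydrazone condensation, driven by excess hydrazine and heat because both ortho positions of ring C are substituted, should give the hydrazone, whose E/Z mixture is used as such.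

Step 6
Reactants: 8 hydrazone of ketone 7
Product: 10 (2R,3S)-7-bromo-2-(2,4-dimethoxyphenyl)-3-(3,5-dimethoxyphenyl)-4-methoxy-2,3-dihydrobenzofuran (cis), via diaryldiazomethane 9 (not isolated)
Conditions: MnO2, CH2Cl2, rt, filtration; Rh2(PTAD)4 (1 mol%) of the appropriate handedness, CH2Cl2, 0 °C to rt
Reagents that add atoms: none
Why: MnO2 dehydrogenates the hydrazone to the diazo compound and the chiral dirhodium tetracarboxylate converts it into a donor/donor carbene that inserts into the activated benzylic C–H of the ether (1,5-insertion closing the dihydrofuran of unit 2), with the catalyst setting C3' as S and the concerted insertion giving the cis C2' epimer that step 7 corrects.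

Step 7
Reactants: 10 (2R,3S)-7-bromo-2-(2,4-dimethoxyphenyl)-3-(3,5-dimethoxyphenyl)-4-methoxy-2,3-dihydrobenzofuran
Product: 11 (2S,3S)-7-bromo-2-(2,4-dihydroxyphenyl)-3-(3,5-dihydroxyphenyl)-2,3-dihydrobenzofuran-4-ol (trans)
Conditions: BBr3 (excess), CH2Cl2, −78 °C to rt; MeOH, then H2O
Reagents that add atoms: none
Why: BBr3 cleaves the five aryl methyl ethers and at the same time reversibly ionises the O1'–C2' bond to the 2,4-dioxygenated benzylic cation, whose reclosure should give the thermodynamically preferred trans isomer while C3' is untouched (Lewis-acid ether cleavage with C2 epimerisation, known for cis-2-(oxyaryl)-3-aryl-dihydrobenzofurans).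

Step 8
Reactants: 11 (2S,3S)-7-bromo-2-(2,4-dihydroxyphenyl)-3-(3,5-dihydroxyphenyl)-2,3-dihydrobenzofuran-4-ol
Product: 12 U2–Br, (2S,3S)-4-(benzyloxy)-2-[2,4-bis(benzyloxy)phenyl]-3-[3,5-bis(benzyloxy)phenyl]-7-bromo-2,3-dihydrobenzofuran
Conditions: BnBr, K2CO3, DMF, rt to 50 °C
Reagents that add atoms: benzyl bromide, BrCc1ccccc1
Why: Williamson benzylation of the five phenols under mild carbonate conditions installs the protecting group that is removable at −78 °C and leaves both stereocentres alone.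

Step 9
Reactants: 12 U2–Br
Product: 14 U2–CHO, (2S,3S)-4-(benzyloxy)-2-[2,4-bis(benzyloxy)phenyl]-3-[3,5-bis(benzyloxy)phenyl]-2,3-dihydrobenzofuran-7-carbaldehyde, via aryllithium 13 (not isolated)
Conditions: n-BuLi, THF, −78 °C; DMF; aq NH4Cl
Reagents that add atoms: N,N-dimethylformamide, CN(C)C=O
Why: Bromine–lithium exchange at −78 °C is faster than any deprotonation of the benzyl ethers and the aryllithium is formylated by DMF (Bouveault formylation), which places the aldehyde on C7' where no electrophilic formylation would be selective.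

Step 10
Reactants: 15 3,5-bis(benzyloxy)benzaldehyde; 16 ethynylmagnesium bromide
Product: 17 rac-1-[3,5-bis(benzyloxy)phenyl]prop-2-yn-1-ol
Conditions: THF, 0 °C; aq NH4Cl
Reagents that add atoms: none
Why: Addition of an alkynyl Grignard reagent to an aromatic aldehyde gives the racemic propargylic alcohol that is resolved in step 11.

Step 11
Reactants: 17 rac-1-[3,5-bis(benzyloxy)phenyl]prop-2-yn-1-ol
Product: 18 (S)-1-[3,5-bis(benzyloxy)phenyl]prop-2-yn-1-ol (recovered enantiomer)
Conditions: Novozym 435 (immobilised Candida antarctica lipase B), vinyl acetate, MTBE, 35 °C, run to just past half conversion; chromatography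
Reagents that add atoms: none
Why: Lipase-catalysed kinetic resolution follows the Kazlauskas rule with aryl as the large and ethynyl as the medium group, so the R alcohol is acetylated and the S alcohol should be recovered in high enantiomeric purity.

Step 12
Reactants: 18 (S)-1-[3,5-bis(benzyloxy)phenyl]prop-2-yn-1-ol
Product: 19 (S)-1-[3,5-bis(benzyloxy)phenyl]prop-2-yn-1-yl methanesulfonate
Conditions: MsCl, Et3N, CH2Cl2, −78 °C; used at once
Reagents that add atoms: methanesulfonyl chloride, CS(=O)(=O)Cl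
Why: O-sulfonylation leaves the C–O bond and hence the configuration intact, and the two meta oxygens disfavour ionisation of this benzylic propargylic mesylate long enough for immediate use.

Step 13
Reactants: 14 U2–CHO; 19 (S)-1-[3,5-bis(benzyloxy)phenyl]prop-2-yn-1-yl methanesulfonate
Product: 21 (1S,2R)-2-[3,5-bis(benzyloxy)phenyl]-1-(U2)but-3-yn-1-ol (anti), via allenylindium iodide mesylate 20 (not isolated)
Conditions: Pd(dppf)Cl2 (5 mol%), InI, THF–HMPA (3:1), rt
Reagents that add atoms: none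
Why: In this palladium-catalysed, indium-mediated propargylation (Marshall reaction) zerovalent palladium displaces the mesylate anti in an SN2' sense, transmetalation with InI gives the chiral allenylindium 20, and its addition to the aldehyde through a closed six-membered SE2' transition state should set C3 by chirality transfer from 19 and C2 anti to it, the minor syn isomer being removed by chromatography.

Step 14
Reactants: 22 3,5-dichloropyridazine
Product: 23 5-(benzyloxy)-3-chloropyridazine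
Conditions: BnOH, NaH, THF, 0 °C
Reagents that add atoms: benzyl alcohol, OCc1ccccc1
Why: Nucleophilic aromatic substitution by an alkoxide on 3,5-dichloropyridazine occurs preferentially at C5, as in the known preparation of the 5-methoxy analogue, leaving the C3 chloride for step 15.

Step 15
Reactants: 21 (1S,2R)-2-[3,5-bis(benzyloxy)phenyl]-1-(U2)but-3-yn-1-ol; 23 5-(benzyloxy)-3-chloropyridazine
Product: 24 5-(benzyloxy)-3-{[(1S,2R)-2-[3,5-bis(benzyloxy)phenyl]-1-(U2)but-3-yn-1-yl]oxy}pyridazine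
Conditions: NaH, THF, 0 °C to 40 °C
Reagents that add atoms: none
Why: Nucleophilic aromatic substitution of the sodium alkoxide at C3 of the chlorodiazine (alpha to nitrogen) forms the aryl ether without breaking the O–C2 bond, so C2 keeps its configuration, and the acidic terminal alkyne C–H buffers any excess base away from the propargylic C3–H.

Step 16
Reactants: 25 (E)-4-(benzyloxy)cinnamic acid
Product: 26 (E)-1-(benzyloxy)-4-(2-bromovinyl)benzene
Conditions: NBS, LiOAc (cat.), MeCN–H2O, rt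
Reagents that add atoms: N-bromosuccinimide, O=C1CCC(=O)N1Br
Why: The catalytic Hunsdiecker bromodecarboxylation of electron-rich cinnamic acids gives the (E)-β-bromostyrene directly.

Step 17
Reactants: 24 terminal alkyne pyridazinyl ether; 26 (E)-1-(benzyloxy)-4-(2-bromovinyl)benzene
Product: 27 5-(benzyloxy)-3-{[(1S,2S,5E)-2-[3,5-bis(benzyloxy)phenyl]-6-[4-(benzyloxy)phenyl]-1-(U2)hex-5-en-3-yn-1-yl]oxy}pyridazine
Conditions: Pd(PPh3)2Cl2 (3 mol%), CuI (6 mol%), Et3N, THF, rt, degassed
Reagents that add atoms: none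
Why: Sonogashira coupling of a terminal alkyne with a vinyl bromide proceeds at room temperature with retention of the E geometry and uses only an amine base, so the stereocentres and the diazine ether should be unaffected.

Step 18
Reactants: 27 enyne pyridazinyl ether
Product: 29 (2S,3S)-6-(benzyloxy)-3-[3,5-bis(benzyloxy)phenyl]-4-[(E)-2-(4-(benzyloxy)phenyl)ethenyl]-2-(U2)-2,3-dihydrobenzofuran (nonabenzyl ether of 30), via bridged diazabicyclooctatriene adduct 28 (not isolated)
Conditions: 1,3,5-triisopropylbenzene (0.005 M), BHT (10 mol%), 2,6-di-tert-butyl-4-methylpyridine (20 mol%), Ar, sealed tube, 200 °C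
Reagents that add atoms: none
Why: On heating, the alkyne adds across C3 and C6 of the diazine in an intramolecular inverse-electron-demand [4+2] cycloaddition to give the 2,3-diazabicyclo[2.2.2]octatriene 28, which loses N2 by retro-[4+2] and so aromatises directly to ring A. The closest known reaction is the thermal conversion of 3-(but-3-ynyloxy)pyridazines into 2,3-dihydrobenzofurans. The dihydrofuran of unit 1 closes as the five-membered ring imposed by the three-atom O1–C2–C3 tether (proximal alkyne carbon onto the oxygen-bearing diazine carbon, C3a–C7a), and ring A closes as the six-membered ring of the cycloadduct (C4–C5). No stereocentre is formed: C2 and C3 are not touched, the (E)-alkene is only a substituent of the dienophile, and both bridgehead epimers of 28 converge on the same arene. The step needs regioselectivity, which the tether enforces because no other pair of diazine carbons can be reached, and survival of the benzylic pyridazinyl ether and of the propargylic C3–H, which a dilute, degassed, acid-free medium buffered by a hindered pyridine and inert benzyl ethers should secure. The donor-substituted conjugated enyne and the two substituents on the tether should offset part of the rate loss caused by the 5-benzyloxy group.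

Step 19
Reactants: 29 nonabenzyl ether of the target
Product: 30 (2S,3S)-2-[(2S,3S)-2-(2,4-dihydroxyphenyl)-3-(3,5-dihydroxyphenyl)-4-hydroxy-2,3-dihydrobenzofuran-7-yl]-3-(3,5-dihydroxyphenyl)-4-[(E)-2-(4-hydroxyphenyl)ethenyl]-2,3-dihydrobenzofuran-6-ol (CNP0397447.1)
Conditions: BCl3, C6HMe5 (excess), CH2Cl2, −78 °C; MeOH quench at −78 °C
Reagents that add atoms: none
Why: BCl3 with pentamethylbenzene as a non-basic benzyl-cation scavenger cleaves aryl benzyl ethers at −78 °C without reduction, so the stilbene should survive, and any reversible opening of the two dihydrofurans can only return the trans isomers that are already in place.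

Compound list
1 | 2-bromo-5-methoxyphenol | Oc1cc(OC)ccc1Br | starting material
2 | 3-bromo-2-hydroxy-6-methoxybenzaldehyde | O=Cc1c(O)c(Br)ccc1OC | intermediate
3 | 2,4-dimethoxybenzyl alcohol | OCc1ccc(OC)cc1OC | starting material
4 | 3-bromo-2-[(2,4-dimethoxybenzyl)oxy]-6-methoxybenzaldehyde | O=Cc1c(OCc2ccc(OC)cc2OC)c(Br)ccc1OC | intermediate
5 | 3,5-dimethoxyphenylmagnesium chloride (THF solution) | COc1cc(OC)cc([Mg]Cl)c1 | starting material
6 | rac-{3-bromo-2-[(2,4-dimethoxybenzyl)oxy]-6-methoxyphenyl}(3,5-dimethoxyphenyl)methanol | OC(c1cc(OC)cc(OC)c1)c1c(OCc2ccc(OC)cc2OC)c(Br)ccc1OC | intermediate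
7 | {3-bromo-2-[(2,4-dimethoxybenzyl)oxy]-6-methoxyphenyl}(3,5-dimethoxyphenyl)methanone | O=C(c1cc(OC)cc(OC)c1)c1c(OCc2ccc(OC)cc2OC)c(Br)ccc1OC | intermediate
8 | hydrazone of 7 (E/Z mixture) | NN=C(c1cc(OC)cc(OC)c1)c1c(OCc2ccc(OC)cc2OC)c(Br)ccc1OC | intermediate
9 | {3-bromo-2-[(2,4-dimethoxybenzyl)oxy]-6-methoxyphenyl}(3,5-dimethoxyphenyl)diazomethane | [N-]=[N+]=C(c1cc(OC)cc(OC)c1)c1c(OCc2ccc(OC)cc2OC)c(Br)ccc1OC | intermediate (not isolated)
10 | (2R,3S)-7-bromo-2-(2,4-dimethoxyphenyl)-3-(3,5-dimethoxyphenyl)-4-methoxy-2,3-dihydrobenzofuran (cis) | Brc1ccc(OC)c2c1O[C@@H](c1ccc(OC)cc1OC)[C@H]2c1cc(OC)cc(OC)c1 | intermediate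
11 | (2S,3S)-7-bromo-2-(2,4-dihydroxyphenyl)-3-(3,5-dihydroxyphenyl)-2,3-dihydrobenzofuran-4-ol (trans) | Brc1ccc(O)c2c1O[C@H](c1ccc(O)cc1O)[C@H]2c1cc(O)cc(O)c1 | intermediate
12 | U2–Br, (2S,3S)-4-(benzyloxy)-2-[2,4-bis(benzyloxy)phenyl]-3-[3,5-bis(benzyloxy)phenyl]-7-bromo-2,3-dihydrobenzofuran | Brc1ccc(OCc3ccccc3)c2c1O[C@H](c1ccc(OCc3ccccc3)cc1OCc1ccccc1)[C@H]2c1cc(OCc2ccccc2)cc(OCc2ccccc2)c1 | intermediate
13 | U2–Li, the 7-lithio derivative of 12 | [Li]c1ccc(OCc3ccccc3)c2c1O[C@H](c1ccc(OCc3ccccc3)cc1OCc1ccccc1)[C@H]2c1cc(OCc2ccccc2)cc(OCc2ccccc2)c1 | intermediate (not isolated)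
14 | U2–CHO, (2S,3S)-4-(benzyloxy)-2-[2,4-bis(benzyloxy)phenyl]-3-[3,5-bis(benzyloxy)phenyl]-2,3-dihydrobenzofuran-7-carbaldehyde | O=Cc1ccc(OCc3ccccc3)c2c1O[C@H](c1ccc(OCc3ccccc3)cc1OCc1ccccc1)[C@H]2c1cc(OCc2ccccc2)cc(OCc2ccccc2)c1 | intermediate
15 | 3,5-bis(benzyloxy)benzaldehyde | O=Cc1cc(OCc2ccccc2)cc(OCc2ccccc2)c1 | starting material
16 | ethynylmagnesium bromide (THF solution) | C#C[Mg]Br | starting material
17 | rac-1-[3,5-bis(benzyloxy)phenyl]prop-2-yn-1-ol | C#CC(O)c1cc(OCc2ccccc2)cc(OCc2ccccc2)c1 | intermediate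
18 | (S)-1-[3,5-bis(benzyloxy)phenyl]prop-2-yn-1-ol | C#C[C@H](O)c1cc(OCc2ccccc2)cc(OCc2ccccc2)c1 | intermediate
19 | (S)-1-[3,5-bis(benzyloxy)phenyl]prop-2-yn-1-yl methanesulfonate | C#C[C@H](OS(C)(=O)=O)c1cc(OCc2ccccc2)cc(OCc2ccccc2)c1 | intermediate
20 | (aS)-{3-[3,5-bis(benzyloxy)phenyl]propa-1,2-dien-1-yl}indium iodide methanesulfonate | [H]C([In](I)OS(C)(=O)=O)=[C@]=C([H])c1cc(OCc2ccccc2)cc(OCc2ccccc2)c1 | intermediate (not isolated)
21 | (1S,2R)-2-[3,5-bis(benzyloxy)phenyl]-1-(U2)but-3-yn-1-ol (anti) | C#C[C@H](c1cc(OCc2ccccc2)cc(OCc2ccccc2)c1)[C@@H](c1ccc(OCc2ccccc2)c2c1O[C@H](c1ccc(OCc3ccccc3)cc1OCc1ccccc1)[C@H]2c1cc(OCc2ccccc2)cc(OCc2ccccc2)c1)O | intermediate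
22 | 3,5-dichloropyridazine | Clc1cc(Cl)cnn1 | starting material
23 | 5-(benzyloxy)-3-chloropyridazine | Clc1cc(OCc2ccccc2)cnn1 | intermediate
24 | 5-(benzyloxy)-3-{[(1S,2R)-2-[3,5-bis(benzyloxy)phenyl]-1-(U2)but-3-yn-1-yl]oxy}pyridazine | C#C[C@H](c1cc(OCc2ccccc2)cc(OCc2ccccc2)c1)[C@@H](c1ccc(OCc2ccccc2)c2c1O[C@H](c1ccc(OCc3ccccc3)cc1OCc1ccccc1)[C@H]2c1cc(OCc2ccccc2)cc(OCc2ccccc2)c1)Oc1cc(OCc2ccccc2)cnn1 | intermediate
25 | (E)-4-(benzyloxy)cinnamic acid | OC(=O)/C=C/c1ccc(OCc2ccccc2)cc1 | starting material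
26 | (E)-1-(benzyloxy)-4-(2-bromovinyl)benzene | Br/C=C/c1ccc(OCc2ccccc2)cc1 | intermediate
27 | 5-(benzyloxy)-3-{[(1S,2S,5E)-2-[3,5-bis(benzyloxy)phenyl]-6-[4-(benzyloxy)phenyl]-1-(U2)hex-5-en-3-yn-1-yl]oxy}pyridazine (precursor of the key step) | c1ccccc1COc1ccc(/C=C/C#C[C@H](c2cc(OCc3ccccc3)cc(OCc3ccccc3)c2)[C@@H](c2ccc(OCc3ccccc3)c3c2O[C@H](c2ccc(OCc4ccccc4)cc2OCc2ccccc2)[C@H]3c2cc(OCc3ccccc3)cc(OCc3ccccc3)c2)Oc2cc(OCc3ccccc3)cnn2)cc1 | intermediate
28 | 2,3-diazabicyclo[2.2.2]octa-2,5,7-triene cycloadduct of 27 (C3a–C7a and C4–C5 formed, N=N bridge still present; either bridgehead configuration) | c1ccccc1COc1ccc(/C=C/C2=C3[C@H](c4cc(OCc5ccccc5)cc(OCc5ccccc5)c4)[C@@H](c4ccc(OCc5ccccc5)c5c4O[C@H](c4ccc(OCc6ccccc6)cc4OCc4ccccc4)[C@H]5c4cc(OCc5ccccc5)cc(OCc5ccccc5)c4)OC34N=NC2C(OCc2ccccc2)=C4)cc1 | intermediate (not isolated)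
29 | (2S,3S)-6-(benzyloxy)-3-[3,5-bis(benzyloxy)phenyl]-4-[(E)-2-(4-(benzyloxy)phenyl)ethenyl]-2-(U2)-2,3-dihydrobenzofuran (nonabenzyl ether of 30; product of the key step) | c1ccccc1COc1ccc(/C=C/c2cc(OCc3ccccc3)cc3c2[C@H](c2cc(OCc4ccccc4)cc(OCc4ccccc4)c2)[C@@H](c2ccc(OCc4ccccc4)c4c2O[C@H](c2ccc(OCc5ccccc5)cc2OCc2ccccc2)[C@H]4c2cc(OCc4ccccc4)cc(OCc4ccccc4)c2)O3)cc1 | intermediate
30 | (2S,3S)-2-[(2S,3S)-2-(2,4-dihydroxyphenyl)-3-(3,5-dihydroxyphenyl)-4-hydroxy-2,3-dihydrobenzofuran-7-yl]-3-(3,5-dihydroxyphenyl)-4-[(E)-2-(4-hydroxyphenyl)ethenyl]-2,3-dihydrobenzofuran-6-ol (CNP0397447.1) | Oc1ccc(/C=C/c2cc(O)cc3c2[C@H](c2cc(O)cc(O)c2)[C@@H](c2ccc(O)c4c2O[C@H](c2ccc(O)cc2O)[C@H]4c2cc(O)cc(O)c2)O3)cc1 | target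

Total step count: 19 steps.
Longest linear sequence: 14 steps (steps 1–9, 13, 15, 17, 18, 19).

Steps most likely to fail

1. Step 18 (key cycloaddition). The enyne may oligomerise, or the benzylic pyridazinyl ether may ionise or eliminate, before the donor-substituted diazine has reacted. Fallback, from 24 back to 29: the stilbene is taken out of the thermolysis and an electron-poor dienophile is matched to the donor-substituted diazine. Coupling of 24 with ethyl chloroformate (Pd(PPh3)2Cl2, CuI, Et3N, THF, rt) should give ethyl (4S,5S)-4-[3,5-bis(benzyloxy)phenyl]-5-{[5-(benzyloxy)pyridazin-3-yl]oxy}-5-(U2)pent-2-ynoate F1. Heating F1 in 1,3,5-triisopropylbenzene should pass through the bridged cycloadduct F2 and, after loss of N2, give ethyl (2S,3S)-6-(benzyloxy)-3-[3,5-bis(benzyloxy)phenyl]-2-(U2)-2,3-dihydrobenzofuran-4-carboxylate F3. DIBAL-H reduction (CH2Cl2, −78 °C) gives the 4-(hydroxymethyl) compound F4 and MnO2 oxidation the 4-carbaldehyde F5. Horner–Wadsworth–Emmons olefination of F5 with diethyl [4-(benzyloxy)benzyl]phosphonate and KOtBu in THF installs the (E)-stilbene and returns to 29.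

2. Step 19 (global debenzylation). BCl3 may ionise the O1–C2 or O1'–C2' bonds, whose benzylic carbons carry ortho- and para-oxygenated aryl groups, with capture of the cations by the scavenger, or cleavage of nine ethers may stay incomplete. Fallback, from 29 back to 30: nucleophilic instead of electrophilic cleavage, with sodium ethanethiolate in DMF at 110 °C under argon followed by acidification to pH 5. The thiolate attacks the benzylic CH2 groups by SN2, no Lewis or Brønsted acid is present, and the fallback makes no new compound (F0).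

3. Step 5 (hydrazone formation). The condensation may stall because both ortho positions of ring C shield the carbonyl carbon, leaving ketone 7 unchanged. Fallback, from 4 back to 8: the C=N bond is made from a nitrile instead of a ketone. Treatment of aldehyde 4 with I2 and aqueous NH3 in THF should give 3-bromo-2-[(2,4-dimethoxybenzyl)oxy]-6-methoxybenzonitrile F6. Addition of Grignard reagent 5 (THF, 60 °C) and a methanol quench give the N-unsubstituted ketimine F7, which is not isolated. Exchange of F7 with hydrazine hydrate and catalytic AcOH in ethanol, with loss of ammonia, gives hydrazone 8.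

Further compounds
F1 | step 18 | ethyl (4S,5S)-4-[3,5-bis(benzyloxy)phenyl]-5-{[5-(benzyloxy)pyridazin-3-yl]oxy}-5-(U2)pent-2-ynoate | CCOC(=O)C#C[C@H](c1cc(OCc2ccccc2)cc(OCc2ccccc2)c1)[C@@H](c1ccc(OCc2ccccc2)c2c1O[C@H](c1ccc(OCc3ccccc3)cc1OCc1ccccc1)[C@H]2c1cc(OCc2ccccc2)cc(OCc2ccccc2)c1)Oc1cc(OCc2ccccc2)cnn1
F2 | step 18 | 2,3-diazabicyclo[2.2.2]octa-2,5,7-triene cycloadduct of F1 (either bridgehead configuration, not isolated) | CCOC(=O)C2=C3[C@H](c4cc(OCc5ccccc5)cc(OCc5ccccc5)c4)[C@@H](c4ccc(OCc5ccccc5)c5c4O[C@H](c4ccc(OCc6ccccc6)cc4OCc4ccccc4)[C@H]5c4cc(OCc5ccccc5)cc(OCc5ccccc5)c4)OC34N=NC2C(OCc2ccccc2)=C4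
F3 | step 18 | ethyl (2S,3S)-6-(benzyloxy)-3-[3,5-bis(benzyloxy)phenyl]-2-(U2)-2,3-dihydrobenzofuran-4-carboxylate | CCOC(=O)c1cc(OCc2ccccc2)cc2c1[C@H](c1cc(OCc3ccccc3)cc(OCc3ccccc3)c1)[C@@H](c1ccc(OCc3ccccc3)c3c1O[C@H](c1ccc(OCc4ccccc4)cc1OCc1ccccc1)[C@H]3c1cc(OCc3ccccc3)cc(OCc3ccccc3)c1)O2
F4 | step 18 | [(2S,3S)-6-(benzyloxy)-3-[3,5-bis(benzyloxy)phenyl]-2-(U2)-2,3-dihydrobenzofuran-4-yl]methanol | OCc1cc(OCc2ccccc2)cc2c1[C@H](c1cc(OCc3ccccc3)cc(OCc3ccccc3)c1)[C@@H](c1ccc(OCc3ccccc3)c3c1O[C@H](c1ccc(OCc4ccccc4)cc1OCc1ccccc1)[C@H]3c1cc(OCc3ccccc3)cc(OCc3ccccc3)c1)O2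
F5 | step 18 | (2S,3S)-6-(benzyloxy)-3-[3,5-bis(benzyloxy)phenyl]-2-(U2)-2,3-dihydrobenzofuran-4-carbaldehyde | O=Cc1cc(OCc2ccccc2)cc2c1[C@H](c1cc(OCc3ccccc3)cc(OCc3ccccc3)c1)[C@@H](c1ccc(OCc3ccccc3)c3c1O[C@H](c1ccc(OCc4ccccc4)cc1OCc1ccccc1)[C@H]3c1cc(OCc3ccccc3)cc(OCc3ccccc3)c1)O2
F6 | step 5 | 3-bromo-2-[(2,4-dimethoxybenzyl)oxy]-6-methoxybenzonitrile | N#Cc1c(OCc2ccc(OC)cc2OC)c(Br)ccc1OC
F7 | step 5 | {3-bromo-2-[(2,4-dimethoxybenzyl)oxy]-6-methoxyphenyl}(3,5-dimethoxyphenyl)methanimine (not isolated) | N=C(c1cc(OC)cc(OC)c1)c1c(OCc2ccc(OC)cc2OC)c(Br)ccc1OC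
F0 | step 19 | none | none
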